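**Plan**
- Retrosynthesis: cut the ester C(=O)–O bond first (quinone diol + hydroxy acid), then both aryl–carbonyl bonds of the naphthoquinone (benzyne + a cyclobutenedione), then the ring–CH2 bond (dimethyl squarate + a neopentyl-type Grignard reagent).
- Enabling feature: the quinone carbons C1(=O)–C2(OH)=C3(alkyl)–C4(=O) are a squaric acid unit, and the benzo ring is unsubstituted, so it can come from symmetrical benzyne.
- Forward: the four-membered dione is made from dimethyl squarate; the quinone ring (ring B) then arises by nickel-mediated insertion of benzyne into the strained C1–C2 acyl–acyl bond (strain-release expansion of the four-membered ring to the six-membered ring).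
- Then the methyl and silyl masks are removed and the side-chain acid is attached by esterification at the primary alcohol.
- Stereochemistry: the only stereocentre (6R tertiary carbinol) comes from (R)-(−)-linalool and is never touched; the E-alkene comes from SeO2 oxidation of the E-methyl group of linalool.

Key step: step 3

Assumption: commercial (R)-(−)-linalool is taken as enantiomerically pure; the enantiomeric purity of the target equals that of the linalool used.

**Step 1**
Reactants: 1 3-bromo-2,2-dimethylpropan-1-ol
Product: 2 (3-bromo-2,2-dimethylpropoxy)(tert-butyl)dimethylsilane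
Conditions: TBSCl, imidazole, DMF, 0 °C → rt
Reagents that add atoms: tert-butyldimethylsilyl chloride (TBSCl), CC(C)(C)[Si](C)(C)Cl
Why: Standard silylation of a primary alcohol; the weak base imidazole avoids the alkoxide that would close to 3,3-dimethyloxetane, and the silyl ether masks the hydroxyl for the organomagnesium step.

**Step 2**
Reactants: 2 (3-bromo-2,2-dimethylpropoxy)(tert-butyl)dimethylsilane; 3 dimethyl squarate (3,4-dimethoxycyclobut-3-ene-1,2-dione)
Product: 6 3-methoxy-4-[3-(tert-butyldimethylsilyloxy)-2,2-dimethylpropyl]cyclobut-3-ene-1,2-dione, via Grignard reagent 4 (not isolated), via cyclobutenone alkoxide 5 (not isolated)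
Conditions: Mg turnings (I2 cat.), THF, reflux; add to 3, THF, −78 °C; then (CF3CO)2O, −78 → 0 °C; aq. NaHCO3
Reagents that add atoms: water, O
Why: Grignard formation from a bromide without β-hydrogens, 1,2-addition to one squarate carbonyl, then trifluoroacetylation and ionisation of the tertiary alkoxide with hydrolytic loss of methanol from the methoxy-stabilised cation should give the 3-alkoxy-4-alkylcyclobutenedione (the standard squarate sequence); the racemic carbinol centre of 5 is destroyed.

**Step 3**
Reactants: 6 3-methoxy-4-[3-(tert-butyldimethylsilyloxy)-2,2-dimethylpropyl]cyclobut-3-ene-1,2-dione; 7 2-(trimethylsilyl)phenyl trifluoromethanesulfonate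
Product: 10 2-methoxy-3-[3-(tert-butyldimethylsilyloxy)-2,2-dimethylpropyl]naphthalene-1,4-dione, via maleoylnickel bipyridine complex 8 (not isolated), via benzyne 9 (not isolated)
Conditions: Ni(cod)2 (1.1 equiv), 2,2'-bipyridine (1.1 equiv), THF, −30 °C → rt; then 7 (1.5 equiv), CsF (3 equiv), MeCN, rt; air, 1 M HCl work-up
Reagents that add atoms: none
Why: Proposed new method: zerovalent nickel should insert into the strained acyl–acyl bond (C1–C2) of 6 to give the five-membered maleoylnickel complex 8 (divalent nickel); benzyne 9, released slowly from 7 by fluoride, should then insert into one Ni–acyl bond, and the seven-membered aryl(acyl)nickel ring should collapse by aryl–acyl reductive elimination, so that both aryl–carbonyl bonds form in one flask operation. The closest known reaction types are the conversion of cyclobutenedione-derived maleoyl and phthaloyl complexes of cobalt and nickel into quinones with alkynes, and the insertion of fluoride-generated arynes into acyl–palladium and carbon–nickel bonds. The only ring closed is the quinone ring (ring B), formed as a formal [4+2] union, that is a two-carbon expansion of the four-membered ring ending in C–C reductive elimination; no stereocentre is created. The step needs cleavage of the dione bond and not of an acyl–vinyl bond, which the weak, strained 1,2-dione bond should secure, and a single aryne insertion without CO loss or aryne oligomerisation, which preforming 8 (no free zerovalent nickel when benzyne appears), slow aryne release and room temperature should secure. Benzyne is symmetrical, so no regiochemical question arises, and the neopentyl silyl ether should tolerate CsF in MeCN at room temperature. Nickel is used in stoichiometric amount because the quinone would bind to or be reduced by zerovalent nickel, and the aerobic acidic work-up should return any hydroquinone to the quinone.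

**Step 4**
Reactants: 10 2-methoxy-3-[3-(tert-butyldimethylsilyloxy)-2,2-dimethylpropyl]naphthalene-1,4-dione
Product: 12 2-hydroxy-3-(3-hydroxy-2,2-dimethylpropyl)naphthalene-1,4-dione, via sodium enolate 11 (not isolated)
Conditions: 2 M aq. NaOH (3 equiv), MeOH/THF, 0 °C → rt; then 3 M HCl to pH 1, rt
Reagents that add atoms: NaOH, [Na+].[OH-]
Why: Hydroxide should add to C2 of the quinone and expel methoxide (addition–elimination at a vinylogous ester) to give the stabilised enolate 11, which resists further attack and ring closure by the side-chain oxygen; acidification then frees the enol and cleaves the primary silyl ether by acid-catalysed solvolysis.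

**Step 5**
Reactants: 13 (R)-(−)-linalool
Product: 14 (2E,6R)-2,6-dimethylocta-2,7-diene-1,6-diol
Conditions: SeO2 (0.2 equiv), t-BuOOH (70% aq., 2.5 equiv), salicylic acid (cat.), CH2Cl2, rt
Reagents that add atoms: SeO2, O=[Se]=O (catalytic oxygen donor); tert-butyl hydroperoxide, CC(C)(C)OO (terminal oxidant)
Why: SeO2 allylic oxidation (ene reaction, then [2,3]-sigmatropic shift) should attack the electron-rich trisubstituted alkene at its E-methyl group and give the (E)-allylic alcohol; the vinyl group and the tertiary carbinol stereocentre are not involved.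

**Step 6**
Reactants: 14 (2E,6R)-2,6-dimethylocta-2,7-diene-1,6-diol
Product: 15 (2E,6R)-6-hydroxy-2,6-dimethylocta-2,7-dienal
Conditions: activated MnO2 (excess), CH2Cl2, rt
Reagents that add atoms: none
Why: MnO2 should oxidise only the primary allylic alcohol (the tertiary one has no carbinol hydrogen) with retention of the E geometry, and any aldehyde already formed in step 5 converges here.

**Step 7**
Reactants: 15 (2E,6R)-6-hydroxy-2,6-dimethylocta-2,7-dienal
Product: 16 (2E,6R)-6-hydroxy-2,6-dimethylocta-2,7-dienoic acid
Conditions: NaClO2, NaH2PO4, 2-methyl-2-butene, t-BuOH/H2O, rt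
Reagents that add atoms: NaClO2, [Na+].[O-]Cl=O
Why: Pinnick oxidation should convert the enal into the acid without touching the alkenes or the tertiary alcohol, 2-methyl-2-butene scavenging the HOCl formed.

**Step 8**
Reactants: 12 2-hydroxy-3-(3-hydroxy-2,2-dimethylpropyl)naphthalene-1,4-dione; 16 (2E,6R)-6-hydroxy-2,6-dimethylocta-2,7-dienoic acid
Product: 18 Rhinacanthin H, 3-(3-hydroxy-1,4-dioxo-1,4-dihydronaphthalen-2-yl)-2,2-dimethylpropyl (2E,6R)-6-hydroxy-2,6-dimethylocta-2,7-dienoate, via mixed anhydride 17 (not isolated)
Conditions: 16 (1.1 equiv), 2,4,6-trichlorobenzoyl chloride (1.1 equiv), Et3N (2.5 equiv), THF, rt; then 12 (1.0 equiv), DMAP (1.5 equiv), toluene, rt; 5% aq. citric acid work-up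
Reagents that add atoms: none
Why: Yamaguchi esterification: DMAP should open 17 at the unhindered aliphatic carbonyl and the acylpyridinium should acylate the primary neopentyl alcohol; the tertiary allylic alcohol is too hindered to compete (lactonisation would need an E-alkene in a seven-membered ring), any O-acyl enol formed at the acidic 2-hydroxyl is a vinylogous mixed anhydride that DMAP returns to the acyl pool or the work-up cleaves, and the stereocentre is untouched.

**Compound list**
1 | 3-bromo-2,2-dimethylpropan-1-ol | OCC(C)(C)CBr | starting material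
2 | (3-bromo-2,2-dimethylpropoxy)(tert-butyl)dimethylsilane | CC(C)(C)[Si](C)(C)OCC(C)(C)CBr | intermediate
3 | dimethyl squarate (3,4-dimethoxycyclobut-3-ene-1,2-dione) | COC1=C(OC)C(=O)C1=O | starting material
4 | [3-(tert-butyldimethylsilyloxy)-2,2-dimethylpropyl]magnesium bromide | CC(C)(C)[Si](C)(C)OCC(C)(C)C[Mg]Br | intermediate
5 | bromomagnesium alkoxide of 4-hydroxy-2,3-dimethoxy-4-[3-(tert-butyldimethylsilyloxy)-2,2-dimethylpropyl]cyclobut-2-en-1-one (racemic) | COC1=C(OC)C(O[Mg]Br)(CC(C)(C)CO[Si](C)(C)C(C)(C)C)C1=O | intermediate
6 | 3-methoxy-4-[3-(tert-butyldimethylsilyloxy)-2,2-dimethylpropyl]cyclobut-3-ene-1,2-dione | COC1=C(CC(C)(C)CO[Si](C)(C)C(C)(C)C)C(=O)C1=O | intermediate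
7 | 2-(trimethylsilyl)phenyl trifluoromethanesulfonate | C[Si](C)(C)c1ccccc1OS(=O)(=O)C(F)(F)F | starting material
8 | (2,2'-bipyridine)nickel maleoyl complex: 1-nickelacyclopent-3-ene-2,5-dione with 3-methoxy and 4-[3-(tert-butyldimethylsilyloxy)-2,2-dimethylpropyl] groups, divalent nickel, N,N-chelated (dative bonds drawn charge-separated) | COC1=C(CC(C)(C)CO[Si](C)(C)C(C)(C)C)C(=O)[Ni-2]2(C1=O)[n+]1ccccc1-c1cccc[n+]12 | intermediate
9 | benzyne (cyclohexa-1,3-dien-5-yne) | C1#CC=CC=C1 | intermediate
10 | 2-methoxy-3-[3-(tert-butyldimethylsilyloxy)-2,2-dimethylpropyl]naphthalene-1,4-dione | COC1=C(CC(C)(C)CO[Si](C)(C)C(C)(C)C)C(=O)c2ccccc2C1=O | intermediate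
11 | sodium 3-[3-(tert-butyldimethylsilyloxy)-2,2-dimethylpropyl]-1,4-dioxo-1,4-dihydronaphthalen-2-olate | CC(C)(C)[Si](C)(C)OCC(C)(C)CC1=C([O-])C(=O)c2ccccc2C1=O.[Na+] | intermediate
12 | 2-hydroxy-3-(3-hydroxy-2,2-dimethylpropyl)naphthalene-1,4-dione | OCC(C)(C)CC1=C(O)C(=O)c2ccccc2C1=O | intermediate
13 | (R)-(−)-linalool, (3R)-3,7-dimethylocta-1,6-dien-3-ol | C=C[C@](C)(O)CCC=C(C)C | starting material
14 | (2E,6R)-2,6-dimethylocta-2,7-diene-1,6-diol | C=C[C@](C)(O)CC/C=C(\C)CO | intermediate
15 | (2E,6R)-6-hydroxy-2,6-dimethylocta-2,7-dienal | C=C[C@](C)(O)CC/C=C(\C)C=O | intermediate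
16 | (2E,6R)-6-hydroxy-2,6-dimethylocta-2,7-dienoic acid | C=C[C@](C)(O)CC/C=C(\C)C(=O)O | intermediate
17 | mixed anhydride of 16 and 2,4,6-trichlorobenzoic acid | C=C[C@](C)(O)CC/C=C(\C)C(=O)OC(=O)c1c(Cl)cc(Cl)cc1Cl | intermediate
18 | Rhinacanthin H, 3-(3-hydroxy-1,4-dioxo-1,4-dihydronaphthalen-2-yl)-2,2-dimethylpropyl (2E,6R)-6-hydroxy-2,6-dimethylocta-2,7-dienoate | C=C[C@](C)(O)CC/C=C(\C)C(=O)OCC(C)(C)CC1=C(O)C(=O)c2ccccc2C1=O | target

**Totals**
Total step count: 8. Longest linear sequence: 5 steps (steps 1, 2, 3, 4, 8); the acid branch is steps 5–7.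

**Steps most likely to fail**

Step 3 (proposed new method). The nickelacycle may lose CO before it meets the aryne, the aryne may oligomerise or insert twice, or the reductive elimination may stall. The fallback uses known chemistry and sets out from 6. Phenyllithium (THF, −78 °C) should add to the more electrophilic carbonyl, the one next to the methoxy-bearing carbon, to give 4-hydroxy-3-methoxy-4-phenyl-2-[3-(tert-butyldimethylsilyloxy)-2,2-dimethylpropyl]cyclobut-2-en-1-one F1. Heating F1 in p-xylene at reflux should open the ring to the aryl vinylketene, which closes onto the phenyl ring and tautomerises (Moore rearrangement) to 2-methoxy-3-[3-(tert-butyldimethylsilyloxy)-2,2-dimethylpropyl]naphthalene-1,4-diol F2. Oxidation of F2 with Ag2O in ether, or with air, should return to the route at 10. In this fallback the two aryl–carbonyl bonds form in separate steps.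

Step 8. The acidic enol hydroxyl may be acylated in competition with the hindered neopentyl alcohol, so that acid is consumed or acyl transfer stays incomplete. The fallback keeps the enol masked as its methyl ether and sets out from 10 and 16. HF·pyridine in THF/pyridine (0 °C → rt) should remove the silyl group to give 3-(3-hydroxy-2,2-dimethylpropyl)-2-methoxynaphthalene-1,4-dione F3. Yamaguchi esterification of F3 with 16 (through 17, as in step 8) should give 3-(3-methoxy-1,4-dioxo-1,4-dihydronaphthalen-2-yl)-2,2-dimethylpropyl (2E,6R)-6-hydroxy-2,6-dimethylocta-2,7-dienoate F4. Brief treatment of F4 with LiOH (2 equiv) in THF/H2O at 0 °C should hydrolyse the vinylogous methyl ester at C2 much faster than the hindered conjugated neopentyl ester and return to the route at 18.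

Step 5. The selenium oxidation may stop at partial conversion, over-oxidise, or transpose or dehydrate the tertiary allylic alcohol under the acidic conditions. The fallback builds the enoate by olefination and sets out from 13. Ozonolysis with about one equivalent of ozone (CH2Cl2/MeOH, −78 °C; then Me2S) should cleave only the trisubstituted alkene and give (5R)-5-ethenyl-5-methyloxolan-2-ol F5, the lactol of (4R)-4-hydroxy-4-methylhex-5-enal. Wittig reaction of F5 with ethyl 2-(triphenylphosphoranylidene)propanoate (toluene, 80 °C) should give, E-selectively, ethyl (2E,6R)-6-hydroxy-2,6-dimethylocta-2,7-dienoate F6. Saponification of F6 with LiOH in THF/H2O should return to the route at 16, bypassing 14 and 15.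

**Further compounds**
F1 | step 3 | 4-hydroxy-3-methoxy-4-phenyl-2-[3-(tert-butyldimethylsilyloxy)-2,2-dimethylpropyl]cyclobut-2-en-1-one (racemic) | COC1=C(CC(C)(C)CO[Si](C)(C)C(C)(C)C)C(=O)C1(O)c1ccccc1
F2 | step 3 | 2-methoxy-3-[3-(tert-butyldimethylsilyloxy)-2,2-dimethylpropyl]naphthalene-1,4-diol | COc1c(CC(C)(C)CO[Si](C)(C)C(C)(C)C)c(O)c2ccccc2c1O
F3 | step 8 | 3-(3-hydroxy-2,2-dimethylpropyl)-2-methoxynaphthalene-1,4-dione | COC1=C(CC(C)(C)CO)C(=O)c2ccccc2C1=O
F4 | step 8 | 3-(3-methoxy-1,4-dioxo-1,4-dihydronaphthalen-2-yl)-2,2-dimethylpropyl (2E,6R)-6-hydroxy-2,6-dimethylocta-2,7-dienoate | C=C[C@](C)(O)CC/C=C(\C)C(=O)OCC(C)(C)CC1=C(OC)C(=O)c2ccccc2C1=O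
F5 | step 5 | (5R)-5-ethenyl-5-methyloxolan-2-ol (mixture of anomers) | C=C[C@]1(C)OC(O)CC1
F6 | step 5 | ethyl (2E,6R)-6-hydroxy-2,6-dimethylocta-2,7-dienoate | C=C[C@](C)(O)CC/C=C(\C)C(=O)OCC
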